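**Retrosynthetic overview**

- The depside ester is never disconnected. It is carried from the start as the propiolate ester of methyl orsellinate (ring A, bought), so ring B is the only ring made.
- Ring B (C1 acyl-bearing, C2 OH, C3 Cl, C4 OMe, C5 H, C6 Me) is cut at C2–C3 and C1–C6. Its C3–C6, with Cl, OMe, H and Me, are C3–C6 of 3-chloro-4-methoxy-6-methyl-2-pyranone, and C1 and C2 are the two alkyne carbons of a 3-borylpropiolate.
- These bonds are formed by Diels–Alder addition of the pyranone to the alkynylboronate, followed by loss of CO2.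
- The ring B 2-hydroxyl is held as a C–B bond (pinacol boronate) until after the cycloaddition, and the ring A 2-hydroxyl as a triisopropylsilyl (TIPS) ether.
- Forward order: pyranone (two steps from triacetic acid lactone); boryl ynoate (three steps from methyl orsellinate); cycloaddition closing ring B; C–B oxidation; desilylation.

Key step: step 6

Remark on the chemistry: the ring A 2-hydroxyl is masked as a TIPS ether from step 4 to step 8, because a free salicylate phenol would consume the amide base in step 5 and could protonate the alkynyl–boron bond on heating. Ring A is numbered as in methyl orsellinate (C1 CO2Me, C2 OH, C4 O-acyl, C6 Me).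

**Step 1**
Reactants: 1 4-hydroxy-6-methyl-2H-pyran-2-one (triacetic acid lactone)
Product: 2 4-methoxy-6-methyl-2H-pyran-2-one
Conditions: Me2SO4, K2CO3, acetone, reflux
Reagents that add atoms: dimethyl sulfate, COS(=O)(=O)OC
Why: O-alkylation (Williamson type) of the vinylogous acid, whose potassium salt is methylated on the 4-oxygen by dimethyl sulfate, the standard way to the 2-pyranone methyl ether.

**Step 2**
Reactants: 2 4-methoxy-6-methyl-2H-pyran-2-one
Product: 3 3-chloro-4-methoxy-6-methyl-2H-pyran-2-one
Conditions: N-chlorosuccinimide (1.05 equiv), AcOH, 60 °C, dark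
Reagents that add atoms: N-chlorosuccinimide, O=C1CCC(=O)N1Cl
Why: Electrophilic chlorination of an enol ether, in which C3 is the β-carbon of the 4-methoxy enol ether and the vinylogous β-position of the ring oxygen and so the most nucleophilic ring carbon, as in the known 3-halogenation of 4-alkoxy-2-pyranones, while ionic conditions in the dark should spare the 6-methyl group.

**Step 3**
Reactants: 4 methyl orsellinate (methyl 2,4-dihydroxy-6-methylbenzoate); 5 propiolic acid
Product: 6 methyl 2-hydroxy-6-methyl-4-(prop-2-ynoyloxy)benzoate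
Conditions: DCC (1.1 equiv), DMAP (5 mol %), CH2Cl2, −20 to 0 °C
Reagents that add atoms: none
Why: Steglich esterification, selective for the free and more acidic 4-hydroxyl because the 2-hydroxyl is locked in a hydrogen bond to the ester carbonyl, with low temperature and little DMAP to suppress oxa-Michael addition to the ynoate.

**Step 4**
Reactants: 6 methyl 2-hydroxy-6-methyl-4-(prop-2-ynoyloxy)benzoate
Product: 7 methyl 6-methyl-4-(prop-2-ynoyloxy)-2-[(triisopropylsilyl)oxy]benzoate
Conditions: TIPSOTf (1.3 equiv), 2,6-lutidine (2 equiv), CH2Cl2, 0 °C to rt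
Reagents that add atoms: triisopropylsilyl trifluoromethanesulfonate, CC(C)[Si](C(C)C)(C(C)C)OS(=O)(=O)C(F)(F)F
Why: O-silylation of a hydrogen-bonded phenol by a silyl triflate with a hindered, non-nucleophilic pyridine base that should neither add to the ynoate nor cleave the aryl ester.

**Step 5**
Reactants: 7 methyl 6-methyl-4-(prop-2-ynoyloxy)-2-[(triisopropylsilyl)oxy]benzoate; 8 2-isopropoxy-4,4,5,5-tetramethyl-1,3,2-dioxaborolane
Product: 11 methyl 6-methyl-4-{[3-(4,4,5,5-tetramethyl-1,3,2-dioxaborolan-2-yl)prop-2-ynoyl]oxy}-2-[(triisopropylsilyl)oxy]benzoate, via lithium acetylide 9 (not isolated), via lithium isopropoxyborate 10 (not isolated)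
Conditions: LiN(SiMe3)2 (1.05 equiv), THF, −78 °C, 15 min; then 8 (1.2 equiv), −78 °C, 1 h; then HCl in Et2O (1.1 equiv), −78 °C to rt; filtered under argon, used crude
Reagents that add atoms: none
Why: Brown-type alkynylboronate synthesis, in which the acidic ynoate C–H is removed by a hindered non-nucleophilic amide at −78 °C, the acetylide is trapped at boron as the tetracoordinate borate, and anhydrous HCl expels isopropanol without aqueous contact.

**Step 6**
Reactants: 3 3-chloro-4-methoxy-6-methyl-2H-pyran-2-one; 11 methyl 6-methyl-4-{[3-(4,4,5,5-tetramethyl-1,3,2-dioxaborolan-2-yl)prop-2-ynoyl]oxy}-2-[(triisopropylsilyl)oxy]benzoate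
Product: 13 methyl 4-{[3-chloro-4-methoxy-6-methyl-2-(4,4,5,5-tetramethyl-1,3,2-dioxaborolan-2-yl)benzoyl]oxy}-6-methyl-2-[(triisopropylsilyl)oxy]benzoate, via bridged lactone 12 (not isolated)
Conditions: 3 (2 equiv), o-dichlorobenzene, sealed tube, argon, 170–180 °C
Reagents that add atoms: none
Why: Thermal, concerted but asynchronous [4+2] cycloaddition of the pyranone diene (C3=C4–C5=C6) to the ynoate, then retro-[4+2] loss of CO2 from the bridged lactone 12, the known reaction type being the 2-pyranone/alkynylboronate benzannulation. Ring B is closed intermolecularly as a six-membered carbocycle, both new bonds (ring B C2–C3 from pyranone C3 to the boron-bearing carbon, ring B C1–C6 from pyranone C6 to the ester-bearing carbon) forming in the one cycloaddition, and CO2 extrusion makes the closure irreversible. The 4-methoxyl on an inner diene carbon and the ring oxygen on the far terminus both place the largest HOMO coefficient on C3, outweighing the lactone carbonyl, while the ester places the largest LUMO coefficient of the alkyne on the β-carbon that carries boron, so the leading bond joins these two atoms and fixes the single orientation the step needs. No stereocentre is created in 13, since the two bridgehead centres of racemic 12 are dictated by the bicyclic frame and vanish on aromatisation. The silyl ether, both esters, the aryl chloride and the pinacol boronate should be inert to heat in an aprotic solvent, and the pyranone is used in excess because the alkyne is the more valuable partner.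

**Step 7**
Reactants: 13 methyl 4-{[3-chloro-4-methoxy-6-methyl-2-(4,4,5,5-tetramethyl-1,3,2-dioxaborolan-2-yl)benzoyl]oxy}-6-methyl-2-[(triisopropylsilyl)oxy]benzoate
Product: 14 methyl 4-[(3-chloro-2-hydroxy-4-methoxy-6-methylbenzoyl)oxy]-6-methyl-2-[(triisopropylsilyl)oxy]benzoate
Conditions: NaBO3·4H2O (3 equiv), THF/H2O (1:1), 0 °C to rt
Reagents that add atoms: sodium perborate (as NaBO3·4H2O), [Na+].[Na+].O[B-]1(O)OO[B-](O)(O)OO1
Why: Oxidation of the aryl C–B bond by peroxoborate attack on boron and 1,2-shift of the aryl group from boron to oxygen, then hydrolysis of the borate, under weakly basic conditions that should spare the doubly ortho-substituted aryl ester, the methyl ester and the TIPS ether.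

**Step 8**
Reactants: 14 methyl 4-[(3-chloro-2-hydroxy-4-methoxy-6-methylbenzoyl)oxy]-6-methyl-2-[(triisopropylsilyl)oxy]benzoate
Product: 15 methyl 4-[(3-chloro-2-hydroxy-4-methoxy-6-methylbenzoyl)oxy]-2-hydroxy-6-methylbenzoate (target)
Conditions: Bu4NF (1.2 equiv), AcOH (1.2 equiv), THF, 0 °C
Reagents that add atoms: none
Why: Fluoride-mediated desilylation of an aryl silyl ether driven by Si–F bond formation, buffered by acetic acid so that the phenoxide is protonated at once and neither ester is cleaved or migrates.

**Compound list**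

1 | 4-hydroxy-6-methyl-2H-pyran-2-one (triacetic acid lactone) | CC1=CC(O)=CC(=O)O1 | starting material
2 | 4-methoxy-6-methyl-2H-pyran-2-one | COC1=CC(=O)OC(C)=C1 | intermediate
3 | 3-chloro-4-methoxy-6-methyl-2H-pyran-2-one | COC1=C(Cl)C(=O)OC(C)=C1 | intermediate
4 | methyl orsellinate (methyl 2,4-dihydroxy-6-methylbenzoate) | COC(=O)c1c(C)cc(O)cc1O | starting material
5 | propiolic acid | C#CC(=O)O | starting material
6 | methyl 2-hydroxy-6-methyl-4-(prop-2-ynoyloxy)benzoate | COC(=O)c1c(C)cc(OC(=O)C#C)cc1O | intermediate
7 | methyl 6-methyl-4-(prop-2-ynoyloxy)-2-[(triisopropylsilyl)oxy]benzoate | COC(=O)c1c(C)cc(OC(=O)C#C)cc1O[Si](C(C)C)(C(C)C)C(C)C | intermediate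
8 | 2-isopropoxy-4,4,5,5-tetramethyl-1,3,2-dioxaborolane | CC(C)OB1OC(C)(C)C(C)(C)O1 | starting material
9 | lithium acetylide of 7 (lithium on the terminal alkyne carbon; not isolated) | [Li]C#CC(=O)Oc1cc(C)c(C(=O)OC)c(O[Si](C(C)C)(C(C)C)C(C)C)c1 | intermediate
10 | lithium alkynyl(isopropoxy)(pinacolato)borate from 9 and 8 (not isolated) | [Li+].COC(=O)c1c(C)cc(OC(=O)C#C[B-]2(OC(C)C)OC(C)(C)C(C)(C)O2)cc1O[Si](C(C)C)(C(C)C)C(C)C | intermediate
11 | methyl 6-methyl-4-{[3-(4,4,5,5-tetramethyl-1,3,2-dioxaborolan-2-yl)prop-2-ynoyl]oxy}-2-[(triisopropylsilyl)oxy]benzoate | COC(=O)c1c(C)cc(OC(=O)C#CB2OC(C)(C)C(C)(C)O2)cc1O[Si](C(C)C)(C(C)C)C(C)C | intermediate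
12 | racemic 4-(methoxycarbonyl)-3-methyl-5-[(triisopropylsilyl)oxy]phenyl 4-chloro-8-methoxy-1-methyl-3-oxo-5-(4,4,5,5-tetramethyl-1,3,2-dioxaborolan-2-yl)-2-oxabicyclo[2.2.2]octa-5,7-diene-6-carboxylate (bridged lactone; not isolated) | ClC12C(=O)OC(C)(C=C1OC)C(C(=O)Oc1cc(C)c(C(=O)OC)c(O[Si](C(C)C)(C(C)C)C(C)C)c1)=C2B1OC(C)(C)C(C)(C)O1 | intermediate
13 | methyl 4-{[3-chloro-4-methoxy-6-methyl-2-(4,4,5,5-tetramethyl-1,3,2-dioxaborolan-2-yl)benzoyl]oxy}-6-methyl-2-[(triisopropylsilyl)oxy]benzoate | COC(=O)c1c(C)cc(OC(=O)c2c(C)cc(OC)c(Cl)c2B3OC(C)(C)C(C)(C)O3)cc1O[Si](C(C)C)(C(C)C)C(C)C | intermediate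
14 | methyl 4-[(3-chloro-2-hydroxy-4-methoxy-6-methylbenzoyl)oxy]-6-methyl-2-[(triisopropylsilyl)oxy]benzoate | COC(=O)c1c(C)cc(OC(=O)c2c(C)cc(OC)c(Cl)c2O)cc1O[Si](C(C)C)(C(C)C)C(C)C | intermediate
15 | methyl 4-[(3-chloro-2-hydroxy-4-methoxy-6-methylbenzoyl)oxy]-2-hydroxy-6-methylbenzoate | COC(=O)c1c(C)cc(OC(=O)c2c(C)cc(OC)c(Cl)c2O)cc1O | target

**Step count**

Total: 8 steps. Longest linear sequence: 6 steps (steps 3, 4, 5, 6, 7, 8).

**Steps most likely to fail**

1. Step 6. The cycloaddition joins two fully substituted carbons (C3 bearing chlorine and the boron-bearing alkyne carbon), so it may be slow enough for thermal oligomerisation or protodeboronation of the alkynylboronate to win. The boryl group may also erode the orientation set by the ester. Fallback, setting out from 3 and 7: heating 3 with the terminal ynoate 7 (o-dichlorobenzene, 160–170 °C) removes boron from the cycloaddition. The pyranone C3 should again bond to the ynoate β-carbon, which now carries only hydrogen, and the boron-free bridged lactone F1 should lose CO2 to give the ring B 2-unsubstituted depside silyl ether F2. The only C–H ortho to an ester carbonyl in F2 is ring B C2–H, since both ortho positions of the ring A ester are substituted. Ester-directed iridium-catalysed ortho C–H borylation ([Ir(OMe)(cod)]2, P[3,5-(CF3)2C6H3]3, B2pin2, octane, 80 °C) should therefore place boron there, and the route is rejoined at 13.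

2. Step 5. The lithium acetylide may attack the aryl ester of a second molecule, or the electron-poor borate may revert to the terminal alkyne on acidification, so that the alkynylboronate is not obtained clean. Fallback, setting out from 7: base-free bromination of the alkyne C–H (N-bromosuccinimide, AgNO3 10 mol %, acetone, rt) should give the 3-bromopropiolate ester F3. Heating F3 with 3 (o-dichlorobenzene, 150–160 °C) should proceed with the same ester-controlled orientation through the bromo bridged lactone F4 and loss of CO2 to the ring B 2-bromo depside silyl ether F5. Miyaura borylation (B2pin2, KOAc, PdCl2(dppf), dioxane, 90 °C), selective for C–Br over C–Cl, then returns the route to 13.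

3. Step 7. Hydroperoxide-type nucleophiles may cleave the aryl ester or the methyl ester, and the crowded boronate flanked by chlorine and the ester may protodeboronate in base faster than it oxidises. Fallback, setting out from 13: aqueous KHF2 in MeOH at rt should convert the pinacol boronate into the potassium aryltrifluoroborate with free ring A phenol F6. KHF2 in methanol is a known reagent for cleaving phenolic silyl ethers, so the TIPS group should be removed in the same operation. Oxidation of F6 with KHSO5 (as Oxone, 2KHSO5·KHSO4·K2SO4) in acetone/H2O at rt, a fast and non-basic C–B oxidation, should then give 15 directly, bypassing 14.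

**Further compounds**

F1 | step 6 | racemic 4-(methoxycarbonyl)-3-methyl-5-[(triisopropylsilyl)oxy]phenyl 4-chloro-8-methoxy-1-methyl-3-oxo-2-oxabicyclo[2.2.2]octa-5,7-diene-6-carboxylate (not isolated) | ClC12C(=O)OC(C)(C=C1OC)C(C(=O)Oc1cc(C)c(C(=O)OC)c(O[Si](C(C)C)(C(C)C)C(C)C)c1)=C2
F2 | step 6 | methyl 4-[(5-chloro-4-methoxy-2-methylbenzoyl)oxy]-6-methyl-2-[(triisopropylsilyl)oxy]benzoate | COC(=O)c1c(C)cc(OC(=O)c2cc(Cl)c(OC)cc2C)cc1O[Si](C(C)C)(C(C)C)C(C)C
F3 | step 5 | methyl 4-[(3-bromoprop-2-ynoyl)oxy]-6-methyl-2-[(triisopropylsilyl)oxy]benzoate | COC(=O)c1c(C)cc(OC(=O)C#CBr)cc1O[Si](C(C)C)(C(C)C)C(C)C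
F4 | step 5 | racemic 4-(methoxycarbonyl)-3-methyl-5-[(triisopropylsilyl)oxy]phenyl 5-bromo-4-chloro-8-methoxy-1-methyl-3-oxo-2-oxabicyclo[2.2.2]octa-5,7-diene-6-carboxylate (not isolated) | ClC12C(=O)OC(C)(C=C1OC)C(C(=O)Oc1cc(C)c(C(=O)OC)c(O[Si](C(C)C)(C(C)C)C(C)C)c1)=C2Br
F5 | step 5 | methyl 4-[(2-bromo-3-chloro-4-methoxy-6-methylbenzoyl)oxy]-6-methyl-2-[(triisopropylsilyl)oxy]benzoate | COC(=O)c1c(C)cc(OC(=O)c2c(C)cc(OC)c(Cl)c2Br)cc1O[Si](C(C)C)(C(C)C)C(C)C
F6 | step 7 | potassium {6-chloro-2-[(3-hydroxy-4-(methoxycarbonyl)-5-methylphenoxy)carbonyl]-5-methoxy-3-methylphenyl}trifluoroborate | [K+].COC(=O)c1c(C)cc(OC(=O)c2c(C)cc(OC)c(Cl)c2[B-](F)(F)F)cc1O
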